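**Retrosynthetic overview**
- Feature: the strategy rests on the flavone O1–C8a aryl ether bond of ring C. C8a belongs to ring A and stands ortho to the C4 carbonyl (through C4a). A fluorine on C8a therefore makes C8a=C4a–C4=O a vinylogous acyl fluoride that the C2 enolate oxygen can attack.
- Disconnections, backwards: the five O-benzyl groups come off first. O1–C8a (ring C) then leads to a 2-benzyloxy-1,3-diketone, and C2–C3 leads to the enolate of a ring A α-benzyloxy ketone plus the acid chloride of the ring B benzodioxane.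
- Ring A ketone: 1,3,5-trifluorobenzene, two fluoride displacements by benzyl oxide, bromination, Br/Li exchange and Weinreb acylation. The third fluorine is kept for the key step.
- Benzodioxane: an Evans syn glycolate aldol of an aryloxyacetyl imide with O-benzylvanillin sets both stereocentres with the O4–C3 bond already in place. The benzylic hydroxyl then displaces a fluoride para to the ester with retention at both carbons, which gives the trans (2R,3R) ring.
- Ring order: the dioxane ring is closed in step 8 and ring C in step 12. Rings A, B and the guaiacyl ring are bought.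

Key step: step 12

Assumption: rings A and C carry flavone numbering (O1, C2, C3, C4, C4a, C5 to C8, C8a). The dioxane carries 1,4-benzodioxine numbering (O1, C2 with the aryl group, C3 with the CH2O group, O4). Compounds 6, 11 and 13 are taken as purchasable.

**Step 1**
Reactants: 1 1,3,5-trifluorobenzene; 2 benzyl alcohol
Product: 4 1,3-bis(benzyloxy)-5-fluorobenzene, via 1-(benzyloxy)-3,5-difluorobenzene 3 (not isolated)
Conditions: 2 (2.1 equiv), NaH (2.2 equiv), NMP, 0 °C to rt, then 110 °C (sealed vessel)
Reagents that add atoms: none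
Why: Twofold nucleophilic aromatic substitution, in which each fluorine of 1 is activated inductively by the two meta fluorines and every benzyloxy group that enters lowers that activation, so two equivalents of benzyl oxide should stop at the symmetrical monofluoride 4, where no regiochemical question arises.

**Step 2**
Reactants: 4 1,3-bis(benzyloxy)-5-fluorobenzene
Product: 5 1,5-bis(benzyloxy)-2-bromo-3-fluorobenzene
Conditions: NBS (1.0 equiv), MeCN, 0 °C to rt, dark
Reagents that add atoms: N-bromosuccinimide, O=C1CCC(=O)N1Br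
Why: Electrophilic aromatic bromination, in which the position para to one benzyloxy group, ortho to the other and next to the small fluorine is as activated as the position between the two benzyloxy groups but far less crowded, as is usual for 5-substituted resorcinol diethers, while ionic conditions in the dark spare the benzylic CH2 groups.

**Step 3**
Reactants: 5 1,5-bis(benzyloxy)-2-bromo-3-fluorobenzene; 6 2-(benzyloxy)-N-methoxy-N-methylacetamide
Product: 9 2-(benzyloxy)-1-[2,4-bis(benzyloxy)-6-fluorophenyl]ethan-1-one, via aryllithium 7 (not isolated), via lithium hemiaminal adduct 8 (not isolated)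
Conditions: n-BuLi, THF, −78 °C; 6, −78 °C; then 1 M HCl
Reagents that add atoms: none
Why: Bromine–lithium exchange followed by Weinreb ketone synthesis, in which exchange at −78 °C outruns benzylic deprotonation, the ortho-fluoroaryllithium 7 does not lose LiF at this temperature, and the chelated tetrahedral adduct 8 holds until the acidic quench and so prevents a second addition.

**Step 4**
Reactants: 10 methyl 4-fluoro-3-hydroxybenzoate; 11 (4S)-4-benzyl-3-(chloroacetyl)-1,3-oxazolidin-2-one
Product: 12 methyl 3-{2-[(4S)-4-benzyl-2-oxo-1,3-oxazolidin-3-yl]-2-oxoethoxy}-4-fluorobenzoate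
Conditions: K2CO3, NaI (cat), acetone, rt to 40 °C
Reagents that add atoms: none
Why: Williamson ether synthesis, in which the acidic phenol of 10 is alkylated at the very reactive α-chloro imide carbon under carbonate conditions too mild to cleave the imide or the methyl ester, and which fixes the oxygen meta to the ester on the future dioxane C3.

**Step 5**
Reactants: 12 methyl 3-{2-[(4S)-4-benzyl-2-oxo-1,3-oxazolidin-3-yl]-2-oxoethoxy}-4-fluorobenzoate; 13 4-(benzyloxy)-3-methoxybenzaldehyde
Product: 16 syn aldol adduct methyl 3-({(2S,3R)-1-[(4S)-4-benzyl-2-oxo-1,3-oxazolidin-3-yl]-3-[4-(benzyloxy)-3-methoxyphenyl]-3-hydroxy-1-oxopropan-2-yl}oxy)-4-fluorobenzoate, via Z-dibutylboron enolate 14 (not isolated), via dibutylboron aldolate 15 (not isolated)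
Conditions: Bu2BOTf, Et3N, CH2Cl2, −78 to 0 °C; 13, −78 to 0 °C; then H2O2, MeOH, pH 7 buffer, 0 °C
Reagents that add atoms: none
Why: Evans syn glycolate aldol, in which soft enolisation gives the Z boron enolate 14 that reacts through a chair Zimmerman–Traxler transition state on the face away from the benzyl group of the (S)-auxiliary, so the (2S,3R) syn adduct should form and both stereocentres of the target are set here.

**Step 6**
Reactants: 16 syn aldol adduct
Product: 17 methyl 3-({(1R,2R)-1-[4-(benzyloxy)-3-methoxyphenyl]-1,3-dihydroxypropan-2-yl}oxy)-4-fluorobenzoate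
Conditions: NaBH4, THF–H2O (4:1), 0 °C to rt
Reagents that add atoms: none
Why: Chemoselective reductive cleavage of the N-acyloxazolidinone, in which the activated exocyclic imide carbonyl is reduced to the primary alcohol while the methyl benzoate is left, the auxiliary is released, and neither stereocentre is touched (the descriptor of the aryloxy carbon changes from S to R only because the priorities change).

**Step 7**
Reactants: 17 methyl 3-({(1R,2R)-1-[4-(benzyloxy)-3-methoxyphenyl]-1,3-dihydroxypropan-2-yl}oxy)-4-fluorobenzoate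
Product: 19 methyl 3-({(1R,2R)-3-(benzyloxy)-1-[4-(benzyloxy)-3-methoxyphenyl]-1-hydroxypropan-2-yl}oxy)-4-fluorobenzoate, via dibutylstannylene acetal 18 (not isolated)
Conditions: Bu2SnO, toluene, reflux (−H2O); then BnBr, Bu4NI (cat), 90 °C
Reagents that add atoms: benzyl bromide, BrCc1ccccc1
Why: Regioselective O-alkylation through a dibutylstannylene acetal, in which the less hindered primary oxygen of the six-membered acetal 18 is the more nucleophilic one, so benzyl bromide should give the primary benzyl ether under neutral conditions that cannot start fluoride displacement.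

**Step 8**
Reactants: 19 methyl 3-({(1R,2R)-3-(benzyloxy)-1-[4-(benzyloxy)-3-methoxyphenyl]-1-hydroxypropan-2-yl}oxy)-4-fluorobenzoate
Product: 21 methyl (2R,3R)-2-[4-(benzyloxy)-3-methoxyphenyl]-3-[(benzyloxy)methyl]-2,3-dihydro-1,4-benzodioxine-6-carboxylate (trans), via sodium alkoxide 20 (not isolated)
Conditions: NaH, DMF, 0 °C to rt
Reagents that add atoms: none
Why: Intramolecular SNAr, in which the benzylic alkoxide 20 displaces the fluoride para to the ester in a six-membered closure with both C–O bonds at the stereocentres left intact, so the syn (1R,2R) relationship becomes the trans diequatorial (2R,3R) benzodioxane, while a Smiles-type ipso attack is not activated because that carbon is meta to the ester.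

**Step 9**
Reactants: 21 methyl (2R,3R)-benzodioxine-6-carboxylate
Product: 23 (2R,3R)-2-[4-(benzyloxy)-3-methoxyphenyl]-3-[(benzyloxy)methyl]-2,3-dihydro-1,4-benzodioxine-6-carboxylic acid, via lithium carboxylate 22 (not isolated)
Conditions: LiOH, THF–MeOH–H2O, 40 °C; then 1 M HCl
Reagents that add atoms: lithium hydroxide, [Li+].[OH-]
Why: Saponification by acyl substitution at the methyl ester, to which the ethers and the two stereocentres, which bear no acidic hydrogen, are inert.

**Step 10**
Reactants: 23 (2R,3R)-benzodioxine-6-carboxylic acid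
Product: 24 (2R,3R)-2-[4-(benzyloxy)-3-methoxyphenyl]-3-[(benzyloxy)methyl]-2,3-dihydro-1,4-benzodioxine-6-carbonyl chloride
Conditions: 1-chloro-N,N,2-trimethylprop-1-en-1-amine, CH2Cl2, 0 °C to rt; solvent removed
Reagents that add atoms: 1-chloro-N,N,2-trimethylprop-1-en-1-amine, CC(C)=C(Cl)N(C)C
Why: Acid chloride formation with an α-chloroenamine under neutral conditions, which releases no HCl and so does not endanger the electron-rich benzylic C2–O1 bond of the dioxane or the benzyl ethers.

**Step 11**
Reactants: 9 2-(benzyloxy)-1-[2,4-bis(benzyloxy)-6-fluorophenyl]ethan-1-one; 24 (2R,3R)-benzodioxine-6-carbonyl chloride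
Product: 27 1-[2,4-bis(benzyloxy)-6-fluorophenyl]-2-(benzyloxy)-3-{(2R,3R)-2-[4-(benzyloxy)-3-methoxyphenyl]-3-[(benzyloxy)methyl]-2,3-dihydro-1,4-benzodioxin-6-yl}propane-1,3-dione (both epimers at the central carbon), via lithium enolate 25 (not isolated), via lithium diketonate 26 (not isolated)
Conditions: 9 (2 equiv), LiN(SiMe3)2 (2 equiv), THF, −78 °C; 24, −78 to −20 °C; then 1 M HCl
Reagents that add atoms: none
Why: Crossed Claisen-type C-acylation of a ketone enolate, in which the chelated lithium enolate 25 attacks the unhindered aroyl chloride at carbon at low temperature, its second equivalent stores the more acidic product as diketonate 26 and so blocks a second acylation, and the central stereocentre is left uncontrolled because it vanishes in the next step.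

**Step 12**
Reactants: 27 2-benzyloxy-1,3-diketone
Product: 30 3,5,7-tris(benzyloxy)-2-{(2R,3R)-2-[4-(benzyloxy)-3-methoxyphenyl]-3-[(benzyloxy)methyl]-2,3-dihydro-1,4-benzodioxin-6-yl}-4H-chromen-4-one (pentabenzyl ether of the target), via potassium enolate 28 (not isolated), via Meisenheimer adduct 29 (not isolated)
Conditions: K2CO3 (3 equiv), dry DMF, 90 °C, N2
Reagents that add atoms: none
Why: K2CO3 removes the proton of the central CH (future C3), and in the U-shaped enolate 28 the oxygen on the ring B side (future O1) lies next to the fluorine-bearing carbon of ring A (future C8a). This oxygen adds to C8a, the charge passes through C4a into the C4 carbonyl (Meisenheimer adduct 29) and fluoride leaves, which forms O1–C8a and delivers ring C directly as the aromatic 3-benzyloxy-4-pyranone; the closest known reaction type is the base-mediated intramolecular SNAr of 1-(2-haloaryl)-1,3-diketones to flavones and chromones. Ring C closes by a 6-endo-trig addition to the C8a=C4a–C4=O unit, since both carbons of the attacked double bond end up in the new ring, and only the C–F bond that breaks afterwards is exocyclic. No stereocentre is created: the labile central carbon of 27 becomes sp2, and dioxane C2 and C3 bear no acidic hydrogen and keep their R configuration. The step needs O- over C-arylation, fluoride over benzyl oxide displacement at the two ortho carbons, and ring closure over retro-Claisen cleavage; attack by the enolate carbon or by the proximal oxygen would need a four-membered ring, fluorine is by far the better activator and leaving group, and dry carbonate in DMF offers no external nucleophile to the diketone. Both benzyloxy groups are meta to C8a, so they do not feed electrons into the attacked carbon and only weaken the carbonyl as acceptor, which is met by heating.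

**Step 13**
Reactants: 30 pentabenzyl ether of the target
Product: 31 3,5,7-trihydroxy-2-[(2R,3R)-2-(4-hydroxy-3-methoxyphenyl)-3-(hydroxymethyl)-2,3-dihydro-1,4-benzodioxin-6-yl]-4H-chromen-4-one (CNP0110568.1)
Conditions: H2 (1 atm), 10% Pd/C, THF–MeOH, rt
Reagents that add atoms: none
Why: Catalytic hydrogenolysis, in which the four aryl benzyl ethers and the primary benzyl ether are cleaved at one atmosphere in a neutral solvent, whereas the secondary, ring-bound benzylic C2–O1 bond of the dioxane and the chromone C2=C3 bond react much more slowly, so both stereocentres persist.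

**Compound list**
1 | 1,3,5-trifluorobenzene | Fc1cc(F)cc(F)c1 | starting material
2 | benzyl alcohol | OCc1ccccc1 | starting material
3 | 1-(benzyloxy)-3,5-difluorobenzene | Fc1cc(F)cc(OCc2ccccc2)c1 | intermediate
4 | 1,3-bis(benzyloxy)-5-fluorobenzene | Fc1cc(OCc2ccccc2)cc(OCc2ccccc2)c1 | intermediate
5 | 1,5-bis(benzyloxy)-2-bromo-3-fluorobenzene | Fc1cc(OCc2ccccc2)cc(OCc2ccccc2)c1Br | intermediate
6 | 2-(benzyloxy)-N-methoxy-N-methylacetamide | CON(C)C(=O)COCc1ccccc1 | starting material
7 | [2,4-bis(benzyloxy)-6-fluorophenyl]lithium | [Li]c1c(F)cc(OCc2ccccc2)cc1OCc1ccccc1 | intermediate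
8 | lithium hemiaminal adduct of 7 and 6 | [Li]OC(COCc1ccccc1)(N(C)OC)c1c(F)cc(OCc2ccccc2)cc1OCc1ccccc1 | intermediate
9 | 2-(benzyloxy)-1-[2,4-bis(benzyloxy)-6-fluorophenyl]ethan-1-one | O=C(COCc1ccccc1)c1c(F)cc(OCc2ccccc2)cc1OCc1ccccc1 | intermediate
10 | methyl 4-fluoro-3-hydroxybenzoate | COC(=O)c1ccc(F)c(O)c1 | starting material
11 | (4S)-4-benzyl-3-(chloroacetyl)-1,3-oxazolidin-2-one | O=C(CCl)N1C(=O)OC[C@@H]1Cc1ccccc1 | starting material
12 | methyl 3-{2-[(4S)-4-benzyl-2-oxo-1,3-oxazolidin-3-yl]-2-oxoethoxy}-4-fluorobenzoate | COC(=O)c1ccc(F)c(OCC(=O)N2C(=O)OC[C@@H]2Cc2ccccc2)c1 | intermediate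
13 | 4-(benzyloxy)-3-methoxybenzaldehyde | COc1cc(C=O)ccc1OCc1ccccc1 | starting material
14 | Z-dibutylboron enolate of 12 | CCCCB(CCCC)O/C(=C\Oc1cc(C(=O)OC)ccc1F)N1C(=O)OC[C@@H]1Cc1ccccc1 | intermediate
15 | dibutylboron aldolate of 16 | COc1cc([C@@H](OB(CCCC)CCCC)[C@@H](C(=O)N2C(=O)OC[C@@H]2Cc2ccccc2)Oc2cc(C(=O)OC)ccc2F)ccc1OCc1ccccc1 | intermediate
16 | (2S,3R) syn aldol adduct on the (4S)-auxiliary | COc1cc([C@@H](O)[C@@H](C(=O)N2C(=O)OC[C@@H]2Cc2ccccc2)Oc2cc(C(=O)OC)ccc2F)ccc1OCc1ccccc1 | intermediate
17 | methyl 3-({(1R,2R)-1-[4-(benzyloxy)-3-methoxyphenyl]-1,3-dihydroxypropan-2-yl}oxy)-4-fluorobenzoate | COc1cc([C@@H](O)[C@@H](CO)Oc2cc(C(=O)OC)ccc2F)ccc1OCc1ccccc1 | intermediate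
18 | (4R,5R) dibutylstannylene acetal of 17 (2,2-dibutyl-1,3,2-dioxastanninane) | COc1cc([C@H]2O[Sn](CCCC)(CCCC)OC[C@H]2Oc2cc(C(=O)OC)ccc2F)ccc1OCc1ccccc1 | intermediate
19 | methyl 3-({(1R,2R)-3-(benzyloxy)-1-[4-(benzyloxy)-3-methoxyphenyl]-1-hydroxypropan-2-yl}oxy)-4-fluorobenzoate | COc1cc([C@@H](O)[C@@H](COCc2ccccc2)Oc2cc(C(=O)OC)ccc2F)ccc1OCc1ccccc1 | intermediate
20 | sodium alkoxide of 19 | COc1cc([C@@H]([O-])[C@@H](COCc2ccccc2)Oc2cc(C(=O)OC)ccc2F)ccc1OCc1ccccc1.[Na+] | intermediate
21 | methyl (2R,3R)-2-[4-(benzyloxy)-3-methoxyphenyl]-3-[(benzyloxy)methyl]-2,3-dihydro-1,4-benzodioxine-6-carboxylate | COc1cc([C@H]2Oc3ccc(C(=O)OC)cc3O[C@@H]2COCc2ccccc2)ccc1OCc1ccccc1 | intermediate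
22 | lithium carboxylate of 23 | COc1cc([C@H]2Oc3ccc(C(=O)[O-])cc3O[C@@H]2COCc2ccccc2)ccc1OCc1ccccc1.[Li+] | intermediate
23 | (2R,3R)-2-[4-(benzyloxy)-3-methoxyphenyl]-3-[(benzyloxy)methyl]-2,3-dihydro-1,4-benzodioxine-6-carboxylic acid | COc1cc([C@H]2Oc3ccc(C(=O)O)cc3O[C@@H]2COCc2ccccc2)ccc1OCc1ccccc1 | intermediate
24 | (2R,3R)-2-[4-(benzyloxy)-3-methoxyphenyl]-3-[(benzyloxy)methyl]-2,3-dihydro-1,4-benzodioxine-6-carbonyl chloride | COc1cc([C@H]2Oc3ccc(C(=O)Cl)cc3O[C@@H]2COCc2ccccc2)ccc1OCc1ccccc1 | intermediate
25 | Z lithium enolate of 9 | [Li]O/C(=C\OCc1ccccc1)c1c(F)cc(OCc2ccccc2)cc1OCc1ccccc1 | intermediate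
26 | lithium diketonate of 27 | COc1cc([C@H]2Oc3ccc(C(O[Li])=C(OCc4ccccc4)C(=O)c4c(F)cc(OCc5ccccc5)cc4OCc4ccccc4)cc3O[C@@H]2COCc2ccccc2)ccc1OCc1ccccc1 | intermediate
27 | 1-[2,4-bis(benzyloxy)-6-fluorophenyl]-2-(benzyloxy)-3-{(2R,3R)-benzodioxin-6-yl}propane-1,3-dione, central carbon unassigned | COc1cc([C@H]2Oc3ccc(C(=O)C(OCc4ccccc4)C(=O)c4c(F)cc(OCc5ccccc5)cc4OCc4ccccc4)cc3O[C@@H]2COCc2ccccc2)ccc1OCc1ccccc1 | intermediate
28 | potassium enolate of 27 | COc1cc([C@H]2Oc3ccc(C([O-])=C(OCc4ccccc4)C(=O)c4c(F)cc(OCc5ccccc5)cc4OCc4ccccc4)cc3O[C@@H]2COCc2ccccc2)ccc1OCc1ccccc1.[K+] | intermediate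
29 | Meisenheimer adduct (C8a sp3 with F and O1, configuration at C8a undefined) | COc1cc([C@H]2Oc3ccc(C4=C(OCc5ccccc5)C([O-])=C5C(OCc6ccccc6)=CC(OCc6ccccc6)=CC5(F)O4)cc3O[C@@H]2COCc2ccccc2)ccc1OCc1ccccc1.[K+] | intermediate
30 | pentabenzyl ether of the target | COc1cc([C@H]2Oc3ccc(-c4oc5cc(OCc6ccccc6)cc(OCc6ccccc6)c5c(=O)c4OCc4ccccc4)cc3O[C@@H]2COCc2ccccc2)ccc1OCc1ccccc1 | intermediate
31 | CNP0110568.1 | COc1cc([C@H]2Oc3ccc(-c4oc5cc(O)cc(O)c5c(=O)c4O)cc3O[C@@H]2CO)ccc1O | target

**Step count**
- Total step count: 13.
- Longest linear sequence: 10 steps (steps 4 to 13, from 10 to 31).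
- The ring A branch (steps 1 to 3) joins at step 11.

**Steps most likely to fail**

1. **Step 12.**
   - What may go wrong: the aryl ketone carries two ortho substituents and is enriched by two benzyloxy groups. It may twist out of conjugation and activate C8a too weakly. At the temperature then needed, retro-Claisen cleavage by traces of water or loss of benzyl groups could overtake ring closure.
   - Fallback: the polarity is turned round and ring C is closed at O1–C2 from a ring A phenol by Baker–Venkataraman chemistry. The fallback sets out from acid chloride 24 and comes back at 30. Houben–Hoesch acylation of phloroglucinol with benzyloxyacetonitrile (ZnCl2, HCl, Et2O, then hot water) would give 2-(benzyloxy)-1-(2,4,6-trihydroxyphenyl)ethan-1-one F1. Two equivalents of BnBr with K2CO3 would leave only the hydrogen-bonded ortho hydroxyl free in 2-(benzyloxy)-1-[2,4-bis(benzyloxy)-6-hydroxyphenyl]ethan-1-one F2. Acylation with 24 in pyridine would give the aryl ester F3, and KOtBu in THF would move the aroyl group to carbon to give the 2-hydroxyaryl diketone F4. Warm AcOH–NaOAc would then cyclodehydrate F4 to 30.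

2. **Step 11.**
   - What may go wrong: the enolate carbon is secondary and alkoxy-substituted. O-acylation, proton exchange with the product and a second acylation may compete with C–C bond formation.
   - Fallback: the acyl substitution is replaced by an aldol addition and an oxidation. The fallback sets out from 24 (with 9) and comes back at 27. LiAlH(OtBu)3 in THF at −78 °C would reduce 24 to the benzodioxine-6-carbaldehyde F5. Addition of enolate 25 would give the β-hydroxy ketone F6 as a mixture at the two new centres, which are later destroyed. Dess–Martin periodinane would oxidise F6 to 27. An aldehyde offers the enolate no O-acylation channel.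

3. **Step 7.**
   - What may go wrong: discrimination between the primary and the benzylic oxygen of the stannylene acetal may be incomplete, with benzylation at the wrong oxygen or at both.
   - Fallback: the two hydroxyls are told apart by steric bulk and the benzyl group is brought in after ring closure. The fallback sets out from diol 17 and comes back at ester 21. TrCl in pyridine would give the primary trityl ether F7, and NaH in DMF would close the dioxane to the trityl-protected benzodioxane F8. Catalytic TsOH in MeOH–CH2Cl2 would free the hydroxymethyl benzodioxane F9, and NaH with BnBr in DMF would give 21.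

**Further compounds**
F1 | step 12 | 2-(benzyloxy)-1-(2,4,6-trihydroxyphenyl)ethan-1-one | O=C(COCc1ccccc1)c1c(O)cc(O)cc1O
F2 | step 12 | 2-(benzyloxy)-1-[2,4-bis(benzyloxy)-6-hydroxyphenyl]ethan-1-one | O=C(COCc1ccccc1)c1c(O)cc(OCc2ccccc2)cc1OCc1ccccc1
F3 | step 12 | aryl ester of F2 with acid 23 | COc1cc([C@H]2Oc3ccc(C(=O)Oc4cc(OCc5ccccc5)cc(OCc5ccccc5)c4C(=O)COCc4ccccc4)cc3O[C@@H]2COCc2ccccc2)ccc1OCc1ccccc1
F4 | step 12 | 2-hydroxyaryl diketone (hydroxy analogue of 27) | COc1cc([C@H]2Oc3ccc(C(=O)C(OCc4ccccc4)C(=O)c4c(O)cc(OCc5ccccc5)cc4OCc4ccccc4)cc3O[C@@H]2COCc2ccccc2)ccc1OCc1ccccc1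
F5 | step 11 | (2R,3R)-2-[4-(benzyloxy)-3-methoxyphenyl]-3-[(benzyloxy)methyl]-2,3-dihydro-1,4-benzodioxine-6-carbaldehyde | COc1cc([C@H]2Oc3ccc(C=O)cc3O[C@@H]2COCc2ccccc2)ccc1OCc1ccccc1
F6 | step 11 | β-hydroxy ketone from 25 and F5 (new centres unassigned) | COc1cc([C@H]2Oc3ccc(C(O)C(OCc4ccccc4)C(=O)c4c(F)cc(OCc5ccccc5)cc4OCc4ccccc4)cc3O[C@@H]2COCc2ccccc2)ccc1OCc1ccccc1
F7 | step 7 | primary trityl ether of 17 | COc1cc([C@@H](O)[C@@H](COC(c2ccccc2)(c2ccccc2)c2ccccc2)Oc2cc(C(=O)OC)ccc2F)ccc1OCc1ccccc1
F8 | step 7 | trityl-protected (2R,3R)-benzodioxane methyl ester | COc1cc([C@H]2Oc3ccc(C(=O)OC)cc3O[C@@H]2COC(c2ccccc2)(c2ccccc2)c2ccccc2)ccc1OCc1ccccc1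
F9 | step 7 | methyl (2R,3R)-2-[4-(benzyloxy)-3-methoxyphenyl]-3-(hydroxymethyl)-2,3-dihydro-1,4-benzodioxine-6-carboxylate | COc1cc([C@H]2Oc3ccc(C(=O)OC)cc3O[C@@H]2CO)ccc1OCc1ccccc1
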